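**Retrosynthetic overview**
- Feature: ring A is the benzene ring of the hydroxyl-free chromene. Its carbons C4a–C5–C6–C7–C8–C8a carry the pyran oxygen O1 on C8a and the acyl carbon on C6, para to each other. This is the pattern left by a 2-oxy-diene adding to an ynone.
- Disconnection 1: cutting the CH2–C(=O) bond next to ring B (benzene ring of the hydroxychromene) by a crossed Claisen gives the ring A methyl ketone and a MOM-protected ring B methyl ester.
- Disconnection 2 (key): cutting C4a–C5 and C6–C7 of ring A (Diels–Alder, then loss of CO2) leads to but-3-yn-2-one and a dimethylpyran-fused 4-alkoxy-2-pyrone. That pyrone comes in one step from 4-hydroxy-2-pyrone and prenal.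
- Disconnection 3: the ring B ester comes from 4-bromoresorcinol by the same prenal annulation, MOM protection and Br→Li→CO2Me exchange.
- Ring order: first the pyran fused to ring A, then ring A itself. Separately, the pyran is fused onto the purchased ring B. The halves are then joined and the phenol is freed.

Key step: step 2

Assumption: the target is drawn as the diketo tautomer. It will exist largely as the chelated enol of the same compound. It holds no stereocentre, so no step has to set one.

**Step 1**
Reactants: 1 4-hydroxy-2H-pyran-2-one; 2 3-methylbut-2-enal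
Product: 4 2,2-dimethyl-2H,5H-pyrano[4,3-b]pyran-5-one, via 1-oxatriene 3 (not isolated)
Conditions: ethylenediammonium diacetate (10 mol %), EtOAc, 60 °C
Reagents that add atoms: none
Why: Knoevenagel condensation of the nucleophilic C3 of 1 with the iminium ion of 2 gives 3, which closes by oxa-6π electrocyclisation onto the C4 ketone oxygen (formal [3+3] annulation, established for 4-hydroxy-6-methyl-2-pyrone and β,β-disubstituted enals), and the catalytic, buffered amine spares the C7–H pyrone from nucleophilic ring opening.

**Step 2**
Reactants: 4 2,2-dimethyl-2H,5H-pyrano[4,3-b]pyran-5-one; 5 but-3-yn-2-one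
Product: 7 1-(2,2-dimethyl-2H-chromen-6-yl)ethanone, via bridged lactone 6 (not isolated)
Conditions: 5 (4 equiv, in portions), BHT (5 mol %), toluene, pressure tube, 140 °C, −CO2
Reagents that add atoms: none
Why: Proposed new method: a thermal normal-electron-demand [4+2] cycloaddition of the ynone across the pyrone diene C4a=C8a–C8=C7 should give the 2-oxabicyclo[2.2.2]octadienone 6, which expels CO2 (C5 and O6) by retro-[4+2] at the reaction temperature and aromatises to 7; the closest known reaction type is the Diels–Alder/decarboxylation of monocyclic 4-alkoxy-2-pyrones with acetylenic esters and ketones, which has not been shown on a 2H-pyran-fused pyrone whose diene terminus (here C4a) is fully substituted. The one ring closed, ring A, closes by intermolecular cycloaddition (bonds C4a–C5 and C6–C7) followed by cycloreversion, not by cyclisation of a chain. The two bridgehead stereocentres of 6 (former C4a and C7, tied to each other by the bicycle, racemic) vanish with the CO2, so no stereocontrol is needed. Regioselectivity is needed: O1 (through C8a=C4a) and O6 (through C7=C8–C8a=C4a) both push electron density onto C4a, which should therefore bond to the electrophilic terminal CH of 5, and this pairing also puts the small end of the alkyne at the crowded terminus, so the acetyl group ends on C6, para to O1, and not on C5. Chemoselectivity is needed as well, because C3=C4–C4a=C8a is a second cisoid diene that could add 5 and lose acetone; the two methyl groups on C2 cover both faces of its C3 terminus, whereas the pyrone is flat and open at C7. Amine-free 4, the radical inhibitor and portionwise addition of 5 hold back trimerisation and polymerisation of the ynone, and thermal opening of the 2H-pyran to 3 is reversible and drains back to 4.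

**Step 3**
Reactants: 8 4-bromoresorcinol; 2 3-methylbut-2-enal
Product: 10 6-bromo-2,2-dimethyl-2H-chromen-7-ol, via quinone methide 9 (not isolated)
Conditions: 2 (1.05 equiv), ethylenediammonium diacetate (20 mol %), toluene, 110 °C
Reagents that add atoms: none
Why: Amine-catalysed Knoevenagel-type condensation followed by oxa-6π electrocyclisation (the known chromene annulation of resorcinols with enals) should start at C6 of 8, which is para to the C3 hydroxyl, is the less crowded of the two doubly activated carbons and is the site at which 8 reacts in Pechmann condensations, while bromine blocks C4 and stays as the handle for the acyl carbon.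

**Step 4**
Reactants: 10 6-bromo-2,2-dimethyl-2H-chromen-7-ol
Product: 11 6-bromo-7-(methoxymethoxy)-2,2-dimethyl-2H-chromene
Conditions: MOMCl (1.5 equiv), K2CO3 (3 equiv), acetone, 0 → 23 °C
Reagents that add atoms: chloromethyl methyl ether (MOMCl), COCCl
Why: Williamson-type O-alkylation masks the only acidic proton as an acetal that withstands n-BuLi and amide base and can later chelate lithium.

**Step 5**
Reactants: 11 6-bromo-7-(methoxymethoxy)-2,2-dimethyl-2H-chromene
Product: 13 methyl 7-(methoxymethoxy)-2,2-dimethyl-2H-chromene-6-carboxylate, via aryllithium 12 (not isolated)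
Conditions: n-BuLi (1.05 equiv), THF, −78 °C; then cannulated into ClCO2Me (3 equiv), THF, −78 → 0 °C
Reagents that add atoms: methyl chloroformate, COC(=O)Cl
Why: Bromine–lithium exchange at −78 °C outruns deprotonation at C8 and gives an aryllithium held by the neighbouring MOM oxygen, and its inverse addition to excess chloroformate (acylation of an organolithium) should stop at the ester.

**Step 6**
Reactants: 7 1-(2,2-dimethyl-2H-chromen-6-yl)ethanone; 13 methyl 7-(methoxymethoxy)-2,2-dimethyl-2H-chromene-6-carboxylate
Product: 15 1-(2,2-dimethyl-2H-chromen-6-yl)-3-[7-(methoxymethoxy)-2,2-dimethyl-2H-chromen-6-yl]propane-1,3-dione, via lithium enolate 14 (not isolated)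
Conditions: 7, LiN(SiMe3)2 (2.3 equiv), THF, −78 °C; then 13, −78 → 40 °C; AcOH quench
Reagents that add atoms: none
Why: In this crossed Claisen condensation 13 has no α-hydrogen and 7 has a single enolisable position, lithium chelation between the MOM oxygen and the ester carbonyl helps the electron-rich ester to accept the enolate, and the second equivalent of base deprotonates the 1,3-diketone and so draws the equilibrium to product.

**Step 7**
Reactants: 15 1-(2,2-dimethyl-2H-chromen-6-yl)-3-[7-(methoxymethoxy)-2,2-dimethyl-2H-chromen-6-yl]propane-1,3-dione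
Product: 16 glyinflanin D, 1-(2,2-dimethyl-2H-chromen-6-yl)-3-(7-hydroxy-2,2-dimethyl-2H-chromen-6-yl)propane-1,3-dione
Conditions: 3 M aq HCl, THF, 23 °C, stopped at full conversion
Reagents that add atoms: none
Why: In this acid-catalysed acetal hydrolysis the aryl MOM ether ortho to the ketone is labilised by the neighbouring carbonyl, so dilute acid at ambient temperature should suffice and stay below what cyclodehydration to the flavone or hydration of the chromene alkenes requires.

**Compound list**
1 | 4-hydroxy-2H-pyran-2-one | O=C1C=C(O)C=CO1 | starting material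
2 | 3-methylbut-2-enal (prenal) | CC(C)=CC=O | starting material
3 | (3E)-3-(3-methylbut-2-en-1-ylidene)-2H-pyran-2,4(3H)-dione (1-oxatriene, not isolated) | CC(C)=C/C=C1\C(=O)C=COC1=O | intermediate
4 | 2,2-dimethyl-2H,5H-pyrano[4,3-b]pyran-5-one | CC1(C)C=CC2=C(C=COC2=O)O1 | intermediate
5 | but-3-yn-2-one | CC(=O)C#C | starting material
6 | 7-acetyl-2-oxabicyclo[2.2.2]octa-5,7-dien-3-one bearing a –CH=CH–CMe2–O– bridge from bridgehead C4 to alkene carbon C5 (bridged lactone, racemic, one enantiomer drawn, not isolated) | CC1(C)C=C[C@@]23C=C(C(C)=O)[C@@H](OC2=O)C=C3O1 | intermediate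
7 | 1-(2,2-dimethyl-2H-chromen-6-yl)ethanone | CC(=O)c1ccc2OC(C)(C)C=Cc2c1 | intermediate
8 | 4-bromoresorcinol | Oc1ccc(Br)c(O)c1 | starting material
9 | (6Z)-4-bromo-3-hydroxy-6-(3-methylbut-2-en-1-ylidene)cyclohexa-2,4-dien-1-one (quinone methide, not isolated) | CC(C)=C/C=C1\C(=O)C=C(O)C(Br)=C1 | intermediate
10 | 6-bromo-2,2-dimethyl-2H-chromen-7-ol | CC1(C)C=Cc2cc(Br)c(O)cc2O1 | intermediate
11 | 6-bromo-7-(methoxymethoxy)-2,2-dimethyl-2H-chromene | COCOc1cc2OC(C)(C)C=Cc2cc1Br | intermediate
12 | [7-(methoxymethoxy)-2,2-dimethyl-2H-chromen-6-yl]lithium (not isolated) | [Li]c1cc2C=CC(C)(C)Oc2cc1OCOC | intermediate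
13 | methyl 7-(methoxymethoxy)-2,2-dimethyl-2H-chromene-6-carboxylate | COCOc1cc2OC(C)(C)C=Cc2cc1C(=O)OC | intermediate
14 | lithium 1-(2,2-dimethyl-2H-chromen-6-yl)ethen-1-olate (not isolated) | [Li]OC(=C)c1ccc2OC(C)(C)C=Cc2c1 | intermediate
15 | 1-(2,2-dimethyl-2H-chromen-6-yl)-3-[7-(methoxymethoxy)-2,2-dimethyl-2H-chromen-6-yl]propane-1,3-dione | COCOc1cc2OC(C)(C)C=Cc2cc1C(=O)CC(=O)c1ccc2OC(C)(C)C=Cc2c1 | intermediate
16 | glyinflanin D | CC1(C)C=Cc2cc(C(=O)CC(=O)c3cc4c(cc3O)OC(C)(C)C=C4)ccc2O1 | target

**Step count**
Total steps: 7. Longest linear sequence: 5 (steps 3, 4, 5, 6, 7). The ring A branch (steps 1, 2) joins at step 6.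

**Steps most likely to fail**

1. Step 2 (the new method).
   - What may go wrong: the ynone may polymerise or cyclotrimerise before the hindered pyrone diene engages. Cycloaddition may take place at the 2H-pyran diene (C3/C8a) with loss of acetone. The pyran may also open thermally and drift away through hydrogen shifts.
   - Fallback: ring A is bought instead of built, using known chemistry. The fallback sets out from 2. Acetalisation with HC(OEt)3 and catalytic NH4NO3 in EtOH gives 1,1-diethoxy-3-methylbut-2-ene F1. F1 is heated with purchased 4-hydroxyacetophenone (CC(=O)c1ccc(O)cc1) and 3-picoline in p-xylene at 140 °C. This is the established chromenylation of electron-poor para-substituted phenols (acetal exchange, loss of ethanol, sigmatropic shift, oxa-6π closure). It comes back to the route at 7.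

2. Step 3.
   - What may go wrong: site selectivity of the C–C bond formation may be poor (C2 against C6 of 8). Closure may go onto the wrong hydroxyl, or 10 may undergo a second annulation at C8.
   - Fallback: the ring carbon is fixed by acylation instead of condensation. The fallback sets out from 8. Friedel–Crafts acylation and oxa-Michael closure with 3-methylbut-2-enoic acid in P2O5/MeSO3H at 60 °C give 6-bromo-7-hydroxy-2,2-dimethylchroman-4-one F2. MOMCl/K2CO3 in acetone gives 6-bromo-7-(methoxymethoxy)-2,2-dimethylchroman-4-one F3. NaBH4 in MeOH gives racemic 6-bromo-7-(methoxymethoxy)-2,2-dimethylchroman-4-ol F4. MsCl/Et3N in CH2Cl2 (0 → 23 °C) then ionises the doubly oxygen-activated benzylic position and eliminates. The fallback comes back to the route at 11.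

3. Step 7.
   - What may go wrong: once the phenol is free, acid may drive hemiketalisation and cyclodehydration of the 2-hydroxyaryl 1,3-diketone to the flavone. Acid may also add water across a chromene alkene.
   - Fallback: the acid step is moved ahead of diketone formation and the phenol is released by fluoride. The fallback sets out from 13. Aqueous HCl in THF cleaves the MOM group at the ester stage to give methyl 7-hydroxy-2,2-dimethyl-2H-chromene-6-carboxylate F5. TBSCl and imidazole in DMF give methyl 7-(tert-butyldimethylsilyloxy)-2,2-dimethyl-2H-chromene-6-carboxylate F6. Acylation of the lithium enolate 14 (from 7 and LiN(SiMe3)2) with F6 is a known use of silyloxybenzoates. It gives 1-[7-(tert-butyldimethylsilyloxy)-2,2-dimethyl-2H-chromen-6-yl]-3-(2,2-dimethyl-2H-chromen-6-yl)propane-1,3-dione F7. n-Bu4NF buffered with AcOH in THF at 0 °C removes the silyl group. The fallback comes back to the route at 16.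

**Further compounds**
F1 | step 2 | 1,1-diethoxy-3-methylbut-2-ene | CCOC(OCC)C=C(C)C
F2 | step 3 | 6-bromo-7-hydroxy-2,2-dimethylchroman-4-one | CC1(C)CC(=O)c2cc(Br)c(O)cc2O1
F3 | step 3 | 6-bromo-7-(methoxymethoxy)-2,2-dimethylchroman-4-one | CC1(C)CC(=O)c2cc(Br)c(OCOC)cc2O1
F4 | step 3 | 6-bromo-7-(methoxymethoxy)-2,2-dimethylchroman-4-ol (racemic) | CC1(C)CC(O)c2cc(Br)c(OCOC)cc2O1
F5 | step 7 | methyl 7-hydroxy-2,2-dimethyl-2H-chromene-6-carboxylate | COC(=O)c1cc2C=CC(C)(C)Oc2cc1O
F6 | step 7 | methyl 7-(tert-butyldimethylsilyloxy)-2,2-dimethyl-2H-chromene-6-carboxylate | COC(=O)c1cc2C=CC(C)(C)Oc2cc1O[Si](C)(C)C(C)(C)C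
F7 | step 7 | 1-[7-(tert-butyldimethylsilyloxy)-2,2-dimethyl-2H-chromen-6-yl]-3-(2,2-dimethyl-2H-chromen-6-yl)propane-1,3-dione | CC(C)(C)[Si](C)(C)Oc1cc2OC(C)(C)C=Cc2cc1C(=O)CC(=O)c1ccc2OC(C)(C)C=Cc2c1
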